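**Retrosynthetic overview**

1. Target ⇐ its C3 ketone, by a reagent-controlled 1,2-reduction in the last step.
2. C3-ketone macrocycle ⇐ an α-methylbutenolide with an E-alkenyl boronate side chain: ring expansion of the five-membered lactone to the ten-membered carbocycle by intramolecular alkenyl transfer to the lactone C=O (C2–C3 bond). The expelled C6 alkoxide closes the α-methylene lactone in the same flask.
3. Butenolide ⇐ C6 aldehyde + methyl (Z)-3-iodo-2-methylacrylate (Nozaki–Hiyama–Kishi coupling, C5–C6 bond, then lactonisation).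
4. C6 aldehyde ⇐ glycol cleavage of a glyceraldehyde-derived dioxolane, which first steers the indium Barbier coupling (C7–C8 bond, both centres) of a 2-(bromomethyl)acrylate with the C8–C2 aldehyde. The angelate goes on C8–OH right after the coupling.
5. C8–C2 aldehyde ⇐ Sharpless epoxidation and hydride opening (C10), alkyne protoboration, oxidation. Ring order: butenolide first, then the ten-membered ring and the methylene lactone together.

Assumption: labels C1–C13 follow germacranolide numbering of the target (ring C1–C10 with C3 and C10 carbinols, C6 lactone O–CH, C7, C8 ester O–CH; C11–C13 the methylene-lactone carbons); Bpin = 4,4,5,5-tetramethyl-1,3,2-dioxaborolan-2-yl; methyl (Z)-3-iodo-2-methylacrylate is taken as a purchasable building block.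

**Route**

Step 1
Reactants: 1 (2E)-3-methylpent-2-en-4-yn-1-ol
Product: 2 [(2S,3S)-3-ethynyl-3-methyloxiran-2-yl]methanol
Conditions: Ti(OiPr)4 (10 mol %), L-(+)-diethyl tartrate (12 mol %), t-BuOOH, 4 Å MS, CH2Cl2, −20 °C
Reagents that add atoms: tert-butyl hydroperoxide, CC(C)(C)OO
Why: Sharpless asymmetric epoxidation of an E-trisubstituted allylic alcohol, in which the L-(+)-tartrate complex delivers oxygen to the face that gives the (2S,3S)-epoxide and so fixes the later C10 carbinol.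

Step 2
Reactants: 2 [(2S,3S)-3-ethynyl-3-methyloxiran-2-yl]methanol
Product: 3 (3R)-3-methylpent-4-yne-1,3-diol
Conditions: NaAlH2(OCH2CH2OMe)2 (1.2 equiv), THF, −20 to 0 °C; aq. KNaC4H4O6
Reagents that add atoms: none
Why: Hydroxyl-directed reductive opening of a 2,3-epoxy alcohol (Red-Al opening) delivers hydride to C2 and leaves the C3–O bond untouched, so the tertiary carbinol is R, and the low temperature keeps the alkyne from hydroalumination.

Step 3
Reactants: 3 (3R)-3-methylpent-4-yne-1,3-diol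
Product: 4 (3R,4E)-3-methyl-5-(Bpin)pent-4-ene-1,3-diol
Conditions: CuCl (5 mol %), Xantphos (5 mol %), NaOtBu (10 mol %), B2pin2 (1.1 equiv), MeOH (2 equiv), THF, rt
Reagents that add atoms: bis(pinacolato)diboron, CC1(C)OB(OC1(C)C)B1OC(C)(C)C(C)(C)O1
Why: Copper-catalysed protoboration (syn borylcupration of the terminal alkyne, then protonation by methanol) gives the E-alkenyl boronate with boron on the terminal carbon and tolerates free hydroxyls.

Step 4
Reactants: 4 (3R,4E)-3-methyl-5-(Bpin)pent-4-ene-1,3-diol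
Product: 5 (3R,4E)-3-hydroxy-3-methyl-5-(Bpin)pent-4-enal
Conditions: TEMPO (10 mol %), PhI(OAc)2 (1.1 equiv), CH2Cl2, 0 °C to rt
Reagents that add atoms: none
Why: The TEMPO/PhI(OAc)2 oxidation takes only the primary alcohol to the aldehyde and leaves the tertiary alcohol and the alkenyl boronate untouched.

Step 5
Reactants: 6 (4R)-2,2-dimethyl-1,3-dioxolane-4-carbaldehyde (D-glyceraldehyde acetonide); 7 methyl acrylate
Product: 8 methyl 2-{[(4R)-2,2-dimethyl-1,3-dioxolan-4-yl](hydroxy)methyl}prop-2-enoate (both carbinol epimers)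
Conditions: DABCO (0.5 equiv), 1,4-dioxane/H2O 1:1, rt
Reagents that add atoms: none
Why: Morita–Baylis–Hillman reaction, whose new carbinol centre may be a mixture because it becomes sp2 in step 6.

Step 6
Reactants: 8 methyl 2-{[(4R)-2,2-dimethyl-1,3-dioxolan-4-yl](hydroxy)methyl}prop-2-enoate
Product: 9 methyl (2Z)-2-(bromomethyl)-3-[(4S)-2,2-dimethyl-1,3-dioxolan-4-yl]prop-2-enoate
Conditions: NBS, Me2S, CH2Cl2, 0 °C to rt
Reagents that add atoms: N-bromosuccinimide, O=C1CCC(=O)N1Br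
Why: Corey–Kim-type activation of the allylic alcohol and SN2' attack of bromide (allylic transposition) give the thermodynamically favoured Z 2-(bromomethyl)enoate without touching the dioxolane centre.

Step 7
Reactants: 5 (3R,4E)-3-hydroxy-3-methyl-5-(Bpin)pent-4-enal; 9 methyl (2Z)-2-(bromomethyl)-3-[(4S)-2,2-dimethyl-1,3-dioxolan-4-yl]prop-2-enoate
Product: 11 methyl (3R,4R,6R,7E)-3-[(4S)-2,2-dimethyl-1,3-dioxolan-4-yl]-4,6-dihydroxy-6-methyl-2-methylidene-8-(Bpin)oct-7-enoate, via allylindium dibromide 10 (not isolated)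
Conditions: In powder (1.5 equiv), THF/H2O 1:1, rt
Reagents that add atoms: none
Why: Indium Barbier 2-(alkoxycarbonyl)allylation, in which the Z-allylindium reacts through a closed chair transition state to give the 7,8-syn adduct and the aldehyde is expected to approach C7 anti to the dioxolane C–O bond in the A(1,3)-minimised conformer, so that the glyceraldehyde centre sets C7 and C8 (oct-7-enoate C3 and C4) as R,R.

Step 8
Reactants: 11 methyl (3R,4R,6R,7E)-3-[(4S)-2,2-dimethyl-1,3-dioxolan-4-yl]-4,6-dihydroxy-6-methyl-2-methylidene-8-(Bpin)oct-7-enoate; 12 angelic acid, (2Z)-2-methylbut-2-enoic acid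
Product: 14 methyl (3R,4R,6R,7E)-3-[(4S)-2,2-dimethyl-1,3-dioxolan-4-yl]-6-hydroxy-6-methyl-4-{[(2Z)-2-methylbut-2-enoyl]oxy}-2-methylidene-8-(Bpin)oct-7-enoate, via mixed anhydride 13 (not isolated)
Conditions: 12, 2,4,6-Cl3C6H2COCl, Et3N, toluene, rt; then 11, DMAP (0.2 equiv), 0 °C to rt
Reagents that add atoms: none
Why: Yamaguchi esterification through the mixed anhydride acylates the secondary C8 hydroxyl (the tertiary C10 hydroxyl is inert), and the mild conditions keep the Z geometry of the angelate.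

Step 9
Reactants: 14 methyl (3R,4R,6R,7E)-3-[(4S)-2,2-dimethyl-1,3-dioxolan-4-yl]-6-hydroxy-6-methyl-4-{[(2Z)-2-methylbut-2-enoyl]oxy}-2-methylidene-8-(Bpin)oct-7-enoate
Product: 16 methyl (3R,4R,6R,7E)-3-formyl-6-hydroxy-6-methyl-4-{[(2Z)-2-methylbut-2-enoyl]oxy}-2-methylidene-8-(Bpin)oct-7-enoate, via diol 15 (not isolated)
Conditions: H5IO6 (1.5 equiv), EtOAc, 0 °C to rt; crude 16 used at once
Reagents that add atoms: none
Why: One-pot acetonide hydrolysis and periodate glycol cleavage (Malaprade reaction) remove the stereodirecting dioxolane as acetone and formaldehyde and leave the C6 aldehyde, with C7 untouched under acidic, base-free conditions.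

Step 10
Reactants: 16 methyl (3R,4R,6R,7E)-3-formyl-6-hydroxy-6-methyl-4-{[(2Z)-2-methylbut-2-enoyl]oxy}-2-methylidene-8-(Bpin)oct-7-enoate; 17 methyl (2Z)-3-iodo-2-methylprop-2-enoate
Product: 20 methyl (3R,4R,6R,7E)-6-hydroxy-6-methyl-4-{[(2Z)-2-methylbut-2-enoyl]oxy}-2-methylidene-3-[(2R)-4-methyl-5-oxo-2,5-dihydrofuran-2-yl]-8-(Bpin)oct-7-enoate, via alkenylchromium dichloride 18 (not isolated), via hydroxy Z-enoate 19 (not isolated)
Conditions: CrCl2 (4 equiv), NiCl2 (2 mol %), DMF, rt; aq. NH4Cl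
Reagents that add atoms: none
Why: Nozaki–Hiyama–Kishi alkenylation is selective for the aldehyde, Felkin–Anh addition (branched C8 carbon anti to the nucleophile) reinforced by 1,3-anti induction from the C8 acyloxy group sets C6 as R, and the Z-γ-hydroxy enoate lactonises at once to the butenolide while the acrylate methyl ester stays open.

Step 11
Reactants: 20 methyl (3R,4R,6R,7E)-6-hydroxy-6-methyl-4-{[(2Z)-2-methylbut-2-enoyl]oxy}-2-methylidene-3-[(2R)-4-methyl-5-oxo-2,5-dihydrofuran-2-yl]-8-(Bpin)oct-7-enoate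
Product: 22 (3aR,4R,6R,7E,10Z,11aR)-6-hydroxy-6,10-dimethyl-3-methylidene-2,9-dioxo-2,3,3a,4,5,6,9,11a-octahydrocyclodeca[b]furan-4-yl (2Z)-2-methylbut-2-enoate, via cyclodecadienone hydroxy ester 21 (not isolated)
Conditions: [Rh(OMe)(cod)]2 (10 mol %), 1,4-dioxane, 70 °C, 20 added over 10 h (final 2 mM)
Reagents that add atoms: none
Why: Proposed new method: ring-expanding acyl substitution catalysed by monovalent rhodium, in which B-to-Rh transmetalation with Rh–OMe gives the E-alkenylrhodium species, whose only reachable electrophile is the butenolide C=O (attack at either enoate or at the angelate would put the E-alkene into a 7- or 8-membered ring), 1,2-addition gives a bridged hemiketal rhodium alkoxide that opens by cleavage of the ring C–O bond to the cyclodecadienone 21 (five- to ten-membered ring expansion, C2–C3 bond), and the released C6 alkoxide lactonises onto the acrylate ester and returns Rh–OMe; the closest known reaction type is the intramolecular acyl substitution of esters by alkenylrhodium intermediates in rhodium-catalysed arylative cyclisations to five-membered ketones, which has not been shown for lactones, ring expansion or medium rings.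

Step 12
Reactants: 22 (3aR,4R,6R,7E,10Z,11aR)-6-hydroxy-6,10-dimethyl-3-methylidene-2,9-dioxo-2,3,3a,4,5,6,9,11a-octahydrocyclodeca[b]furan-4-yl (2Z)-2-methylbut-2-enoate
Product: 23 (3aR,4R,6R,7E,9R,10Z,11aR)-6,9-dihydroxy-6,10-dimethyl-3-methylidene-2-oxo-2,3,3a,4,5,6,9,11a-octahydrocyclodeca[b]furan-4-yl (2Z)-2-methylbut-2-enoate (target)
Conditions: (S)-Me-CBS (1.2 equiv), catecholborane (2.5 equiv), toluene/CH2Cl2, −78 °C
Reagents that add atoms: none
Why: Corey–Bakshi–Shibata reduction gives 1,2-reduction of the cross-conjugated ketone with the α-methyl-substituted enone arm as the large group, so the (S)-oxazaborolidine delivers hydride to give the 9R (C3) carbinol, and the methylene lactone and the esters are not reduced at −78 °C.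

**Compound list**

1 | (2E)-3-methylpent-2-en-4-yn-1-ol | C#C/C(C)=C/CO | starting material
2 | [(2S,3S)-3-ethynyl-3-methyloxiran-2-yl]methanol | OC[C@@H]1O[C@@]1(C)C#C | intermediate
3 | (3R)-3-methylpent-4-yne-1,3-diol | C#C[C@](C)(O)CCO | intermediate
4 | (3R,4E)-3-methyl-5-(4,4,5,5-tetramethyl-1,3,2-dioxaborolan-2-yl)pent-4-ene-1,3-diol | CC1(C)OB(/C=C/[C@](C)(O)CCO)OC1(C)C | intermediate
5 | (3R,4E)-3-hydroxy-3-methyl-5-(4,4,5,5-tetramethyl-1,3,2-dioxaborolan-2-yl)pent-4-enal | CC1(C)OB(/C=C/[C@](C)(O)CC=O)OC1(C)C | intermediate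
6 | (4R)-2,2-dimethyl-1,3-dioxolane-4-carbaldehyde (D-glyceraldehyde acetonide) | O=C[C@H]1COC(C)(C)O1 | starting material
7 | methyl acrylate | C=CC(=O)OC | starting material
8 | methyl 2-{[(4R)-2,2-dimethyl-1,3-dioxolan-4-yl](hydroxy)methyl}prop-2-enoate (both carbinol epimers) | COC(=O)C(=C)C(O)[C@H]1COC(C)(C)O1 | intermediate
9 | methyl (2Z)-2-(bromomethyl)-3-[(4S)-2,2-dimethyl-1,3-dioxolan-4-yl]prop-2-enoate | COC(=O)/C(CBr)=C/[C@H]1COC(C)(C)O1 | intermediate
10 | methyl (2Z)-2-[(dibromoindiganyl)methyl]-3-[(4S)-2,2-dimethyl-1,3-dioxolan-4-yl]prop-2-enoate (allylindium dibromide, trivalent indium; not isolated) | COC(=O)/C(C[In](Br)Br)=C/[C@H]1COC(C)(C)O1 | intermediate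
11 | methyl (3R,4R,6R,7E)-3-[(4S)-2,2-dimethyl-1,3-dioxolan-4-yl]-4,6-dihydroxy-6-methyl-2-methylidene-8-(4,4,5,5-tetramethyl-1,3,2-dioxaborolan-2-yl)oct-7-enoate | C=C(C(=O)OC)[C@@H]([C@H]1COC(C)(C)O1)[C@H](O)C[C@@](C)(O)/C=C/B2OC(C)(C)C(C)(C)O2 | intermediate
12 | angelic acid, (2Z)-2-methylbut-2-enoic acid | C/C=C(/C)C(O)=O | starting material
13 | (2Z)-2-methylbut-2-enoic 2,4,6-trichlorobenzoic anhydride (not isolated) | C/C=C(/C)C(=O)OC(=O)c1c(Cl)cc(Cl)cc1Cl | intermediate
14 | methyl (3R,4R,6R,7E)-3-[(4S)-2,2-dimethyl-1,3-dioxolan-4-yl]-6-hydroxy-6-methyl-4-{[(2Z)-2-methylbut-2-enoyl]oxy}-2-methylidene-8-(4,4,5,5-tetramethyl-1,3,2-dioxaborolan-2-yl)oct-7-enoate | C=C(C(=O)OC)[C@@H]([C@H]1COC(C)(C)O1)[C@H](OC(=O)/C(C)=C\C)C[C@@](C)(O)/C=C/B2OC(C)(C)C(C)(C)O2 | intermediate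
15 | methyl (3S,4R,6R,7E)-3-[(1S)-1,2-dihydroxyethyl]-6-hydroxy-6-methyl-4-{[(2Z)-2-methylbut-2-enoyl]oxy}-2-methylidene-8-(4,4,5,5-tetramethyl-1,3,2-dioxaborolan-2-yl)oct-7-enoate (not isolated) | C=C(C(=O)OC)[C@@H]([C@H](O)CO)[C@H](OC(=O)/C(C)=C\C)C[C@@](C)(O)/C=C/B2OC(C)(C)C(C)(C)O2 | intermediate
16 | methyl (3R,4R,6R,7E)-3-formyl-6-hydroxy-6-methyl-4-{[(2Z)-2-methylbut-2-enoyl]oxy}-2-methylidene-8-(4,4,5,5-tetramethyl-1,3,2-dioxaborolan-2-yl)oct-7-enoate | C=C(C(=O)OC)[C@@H](C=O)[C@H](OC(=O)/C(C)=C\C)C[C@@](C)(O)/C=C/B2OC(C)(C)C(C)(C)O2 | intermediate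
17 | methyl (2Z)-3-iodo-2-methylprop-2-enoate | COC(=O)/C(C)=C\I | starting material
18 | methyl (2Z)-3-(dichlorochromio)-2-methylprop-2-enoate (alkenylchromium dichloride, trivalent chromium; not isolated) | COC(=O)/C(C)=C\[Cr](Cl)Cl | intermediate
19 | methyl (2Z,4R,5S,6R,8R,9E)-4,8-dihydroxy-5-(3-methoxy-3-oxoprop-1-en-2-yl)-2,8-dimethyl-6-{[(2Z)-2-methylbut-2-enoyl]oxy}-10-(4,4,5,5-tetramethyl-1,3,2-dioxaborolan-2-yl)deca-2,9-dienoate (not isolated) | C=C(C(=O)OC)[C@@H]([C@H](O)/C=C(/C)C(=O)OC)[C@H](OC(=O)/C(C)=C\C)C[C@@](C)(O)/C=C/B2OC(C)(C)C(C)(C)O2 | intermediate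
20 | methyl (3R,4R,6R,7E)-6-hydroxy-6-methyl-4-{[(2Z)-2-methylbut-2-enoyl]oxy}-2-methylidene-3-[(2R)-4-methyl-5-oxo-2,5-dihydrofuran-2-yl]-8-(4,4,5,5-tetramethyl-1,3,2-dioxaborolan-2-yl)oct-7-enoate | C=C(C(=O)OC)[C@@H]([C@H]1C=C(C)C(=O)O1)[C@H](OC(=O)/C(C)=C\C)C[C@@](C)(O)/C=C/B2OC(C)(C)C(C)(C)O2 | intermediate
21 | methyl 2-[(1S,2R,3Z,6E,8R,10R)-2,8-dihydroxy-4,8-dimethyl-10-{[(2Z)-2-methylbut-2-enoyl]oxy}-5-oxocyclodeca-3,6-dien-1-yl]prop-2-enoate (not isolated) | C=C(C(=O)OC)[C@H]1[C@H](O)/C=C(/C)C(=O)/C=C/[C@](C)(O)C[C@H]1OC(=O)/C(C)=C\C | intermediate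
22 | (3aR,4R,6R,7E,10Z,11aR)-6-hydroxy-6,10-dimethyl-3-methylidene-2,9-dioxo-2,3,3a,4,5,6,9,11a-octahydrocyclodeca[b]furan-4-yl (2Z)-2-methylbut-2-enoate | C=C1C(=O)O[C@@H]2/C=C(/C)C(=O)/C=C/[C@](C)(O)C[C@@H](OC(=O)/C(C)=C\C)[C@@H]12 | intermediate
23 | (3aR,4R,6R,7E,9R,10Z,11aR)-6,9-dihydroxy-6,10-dimethyl-3-methylidene-2-oxo-2,3,3a,4,5,6,9,11a-octahydrocyclodeca[b]furan-4-yl (2Z)-2-methylbut-2-enoate | C=C1C(=O)O[C@@H]2/C=C(/C)[C@H](O)/C=C/[C@](C)(O)C[C@@H](OC(=O)/C(C)=C\C)[C@@H]12 | target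

**Step count and risks**

Total steps: 12. Longest linear sequence: 10 (steps 1–4, then 7–12).

The three steps most likely to fail:

Step 10. Aldehyde 16 is a β-acyloxy aldehyde with an acidic, allylic α-hydrogen, so loss of angelate (E1cB) or C7 epimerisation can compete. The C6 configuration also rests on Felkin–Anh/1,3-anti control, which is only moderately secure here. The fallback keeps the glyceraldehyde-derived carbinol as C6 (it already has the needed configuration) instead of cleaving and rebuilding it. It sets out from 14 and comes back at 20. Acetonide removal from 14 (CuCl2·2H2O, MeCN, 0 °C) gives the diol 15. TEMPO/PhI(OAc)2 then oxidises its primary alcohol to the α-hydroxy aldehyde F1. A Z-selective Ando olefination (methyl 2-(diphenoxyphosphoryl)propanoate, NaI, DBU, THF, −78 to 0 °C) gives the hydroxy Z-enoate 19, which closes to 20 as in the main route.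

Step 11 (the proposed new ring expansion). The alkenylrhodium species may be protonated by the free C10 hydroxyl (protodeboronation). It may add intermolecularly in conjugate fashion to an acrylate or to the methylene lactone of the product. The butenolide γ-centre (C6) could also epimerise under the rhodium alkoxide. The fallback uses only known reactions. It sets out from 16 and comes back at 23, so steps 10 to 12 are not needed. Nozaki–Hiyama–Kishi coupling of 16 with (2Z)-3-iodo-2-methylprop-2-en-1-ol (CrCl2, cat. NiCl2, DMF) gives the open allylic diol ester F2. PPTS in CH2Cl2 lactonises it to the methylene lactone with a Z-allylic alcohol side chain F3. MnO2 oxidises this to the Z-enal F4. Iododeboronation with retention (NaI, TsNClNa, aq. THF) gives the E-alkenyl iodide F5. A Nozaki–Hiyama–Kishi macrocyclisation (CrCl2, cat. NiCl2, DMSO, 2 mM) then forms the C2–C3 bond and the C3 carbinol and gives 23 directly, with a chiral sulfonamide ligand on chromium if substrate control is poor.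

Step 12. The conformation of the ten-membered ring may decide the face of hydride attack and override the oxazaborolidine, giving the C3 epimer. The fallback turns that outcome to use by inversion. It sets out from 22 and comes back at 23. Luche reduction of 22 (NaBH4, CeCl3·7H2O, MeOH, −78 °C) would then give the 9S alcohol F6. Mitsunobu reaction (HCO2H, PPh3, DIAD, THF, 0 °C) inverts the secondary carbinol to the 9R formate F7. Mild methanolysis (KHCO3, MeOH, 0 °C) gives 23 without touching the angelate or the lactone.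

**Further compounds**

F1 | step 10 | methyl (3S,4R,6R,7E)-6-hydroxy-3-[(1S)-1-hydroxy-2-oxoethyl]-6-methyl-4-{[(2Z)-2-methylbut-2-enoyl]oxy}-2-methylidene-8-(4,4,5,5-tetramethyl-1,3,2-dioxaborolan-2-yl)oct-7-enoate | C=C(C(=O)OC)[C@@H]([C@H](O)C=O)[C@H](OC(=O)/C(C)=C\C)C[C@@](C)(O)/C=C/B2OC(C)(C)C(C)(C)O2
F2 | step 11 | methyl (3S,4R,6R,7E)-3-[(1R,2Z)-1,4-dihydroxy-3-methylbut-2-en-1-yl]-6-hydroxy-6-methyl-4-{[(2Z)-2-methylbut-2-enoyl]oxy}-2-methylidene-8-(4,4,5,5-tetramethyl-1,3,2-dioxaborolan-2-yl)oct-7-enoate | C=C(C(=O)OC)[C@@H]([C@H](O)/C=C(/C)CO)[C@H](OC(=O)/C(C)=C\C)C[C@@](C)(O)/C=C/B2OC(C)(C)C(C)(C)O2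
F3 | step 11 | (1R,3R,4E)-3-hydroxy-1-{(2R,3R)-2-[(1Z)-3-hydroxy-2-methylprop-1-en-1-yl]-4-methylidene-5-oxooxolan-3-yl}-3-methyl-5-(4,4,5,5-tetramethyl-1,3,2-dioxaborolan-2-yl)pent-4-en-1-yl (2Z)-2-methylbut-2-enoate | C=C1C(=O)O[C@H](/C=C(/C)CO)[C@H]1[C@H](OC(=O)/C(C)=C\C)C[C@@](C)(O)/C=C/B2OC(C)(C)C(C)(C)O2
F4 | step 11 | (1R,3R,4E)-3-hydroxy-3-methyl-1-{(2R,3R)-4-methylidene-2-[(1Z)-2-methyl-3-oxoprop-1-en-1-yl]-5-oxooxolan-3-yl}-5-(4,4,5,5-tetramethyl-1,3,2-dioxaborolan-2-yl)pent-4-en-1-yl (2Z)-2-methylbut-2-enoate | C=C1C(=O)O[C@H](/C=C(/C)C=O)[C@H]1[C@H](OC(=O)/C(C)=C\C)C[C@@](C)(O)/C=C/B2OC(C)(C)C(C)(C)O2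
F5 | step 11 | (1R,3R,4E)-3-hydroxy-5-iodo-3-methyl-1-{(2R,3R)-4-methylidene-2-[(1Z)-2-methyl-3-oxoprop-1-en-1-yl]-5-oxooxolan-3-yl}pent-4-en-1-yl (2Z)-2-methylbut-2-enoate | C=C1C(=O)O[C@H](/C=C(/C)C=O)[C@H]1[C@H](OC(=O)/C(C)=C\C)C[C@@](C)(O)/C=C/I
F6 | step 12 | (3aR,4R,6R,7E,9S,10Z,11aR)-6,9-dihydroxy-6,10-dimethyl-3-methylidene-2-oxo-2,3,3a,4,5,6,9,11a-octahydrocyclodeca[b]furan-4-yl (2Z)-2-methylbut-2-enoate | C=C1C(=O)O[C@@H]2/C=C(/C)[C@@H](O)/C=C/[C@](C)(O)C[C@@H](OC(=O)/C(C)=C\C)[C@@H]12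
F7 | step 12 | (3aR,4R,6R,7E,9R,10Z,11aR)-9-(formyloxy)-6-hydroxy-6,10-dimethyl-3-methylidene-2-oxo-2,3,3a,4,5,6,9,11a-octahydrocyclodeca[b]furan-4-yl (2Z)-2-methylbut-2-enoate | C=C1C(=O)O[C@@H]2/C=C(/C)[C@H](OC=O)/C=C/[C@](C)(O)C[C@@H](OC(=O)/C(C)=C\C)[C@@H]12
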